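**Retrosynthetic overview**

1. Target 26 comes from C5 benzoylation after desilylation. Ring C, the spiro 2',6'-dimethoxycyclohexa-2',5'-dienone, is symmetric, so C1 is not stereogenic; it is built by Robinson annulation of C1 aldehyde 16 with 1-methoxybut-3-en-2-one, then α'-hydroxylation, oxidation and O-methylation.
2. Aldehyde 16 comes from the C1 ketone by methoxymethylenation, and the ketone from the C1 dioxolane. The C5 carbinol comes from Corey–Bakshi–Shibata reduction of the C5 aryl ketone.
3. Feature the strategy rests on: in ring B, C3 and C4 are the β- and α-carbons of the C5 ketone, which is bonded to C5a of ring A. Both methyl groups are therefore added to achiral enone 8 (C1 dioxolane, C3=C4, C5=O) by copper-catalysed asymmetric conjugate addition and enolate methylation.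
4. Enone 8 comes from benzosuberone 5 by ketalisation at C1 while the ketone is in the ring, benzylic oxidation at C5 and C3–C4 desaturation. Ketone 5 comes from Friedel–Crafts closure of ring B on 5-(3,4,5-trimethoxyphenyl)pentanoic acid.
5. Ring order: ring A (in 3,4,5-trimethoxybenzaldehyde), ring B (step 3), ring C (step 13).

Key step: step 7

Remark on the chemistry: ring B is numbered C1 (ketal, later spiro carbon), C2, C3, C4, C5 (carbinol carbon), C5a and C9a (shared with ring A, methoxy groups at C7, C8, C9); ring C atoms are primed (C1' carbonyl, C4' = C1); the sense of induction of the phosphoramidite in step 7 is assumed to be the one known for cyclohex-2-enone and cyclohept-2-enone.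

**Route**

Step 1
Reactants: 1 3,4,5-trimethoxybenzaldehyde; 2 (3-carboxypropyl)triphenylphosphonium bromide
Product: 3 5-(3,4,5-trimethoxyphenyl)pent-4-enoic acid (E/Z mixture)
Conditions: KOtBu (2.2 equiv), THF, 0 °C to rt; aq. HCl
Reagents that add atoms: none
Why: Wittig olefination of the aryl aldehyde with the non-stabilised carboxylate ylide attaches the whole five-carbon chain of ring B in one operation, and the E/Z ratio is irrelevant because the alkene is hydrogenated in step 2.

Step 2
Reactants: 3 5-(3,4,5-trimethoxyphenyl)pent-4-enoic acid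
Product: 4 5-(3,4,5-trimethoxyphenyl)pentanoic acid
Conditions: H2 (1 atm), Pd/C (10%), MeOH, rt
Reagents that add atoms: none
Why: Heterogeneous catalytic hydrogenation saturates the styrenic double bond under conditions that leave the aryl methyl ethers and the acid untouched.

Step 3
Reactants: 4 5-(3,4,5-trimethoxyphenyl)pentanoic acid
Product: 5 2,3,4-trimethoxy-6,7,8,9-tetrahydro-5H-benzo[7]annulen-5-one (ring B closed; ketone at C1, C2 to C5 are CH2)
Conditions: P2O5 in MeSO3H (1:10 w/w), rt
Reagents that add atoms: none
Why: Intramolecular Friedel–Crafts acylation closes seven-membered ring B at one of the two equivalent ring A positions ortho to the chain, each activated by an ortho and a para methoxy group, so only the regioisomer with the ketone at C1 can form.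

Step 4
Reactants: 5 benzosuberone with C1 ketone
Product: 6 C1 ethylene ketal of 5 (spiro-1,3-dioxolane at C1)
Conditions: (Me3SiOCH2)2, Me3SiOTf (cat.), CH2Cl2, −20 °C to 0 °C; pyridine quench
Reagents that add atoms: 1,2-bis(trimethylsilyloxy)ethane C[Si](C)(C)OCCO[Si](C)(C)C
Why: Silyl-triflate-catalysed ketalisation with the bis-silyl ether of ethylene glycol is driven irreversibly by formation of hexamethyldisiloxane and runs without free acid or water, which suits this electron-rich aryl ketone while it is held in the ring and has only one ortho neighbour.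

Step 5
Reactants: 6 C1 dioxolane
Product: 7 C5 ketone with C1 dioxolane (C2, C3, C4 are CH2)
Conditions: t-BuOOH (70% aq.), Rh2(cap)4 (1 mol%), NaHCO3, 1,2-dichloroethane, 40 °C
Reagents that add atoms: tert-butyl hydroperoxide CC(C)(C)OO
Why: Radical benzylic C–H oxidation by tert-butylperoxyl radicals from the dirhodium caprolactamate catalyst converts C5, the only benzylic CH2 left because C1 is a quaternary ketal carbon, into the ketone under bicarbonate-buffered conditions that spare the dioxolane.

Step 6
Reactants: 7 C5 ketone with C1 dioxolane
Product: 8 achiral enone (C1 dioxolane, C2 CH2, cis C3=C4 in ring B, C5 ketone)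
Conditions: IBX, 4-methoxypyridine N-oxide, DMSO, rt
Reagents that add atoms: none
Why: IBX dehydrogenation of a ketone to its enone can only introduce the C3=C4 bond, because C4 is the sole α-CH2 and quaternary C1 blocks a second desaturation, and the N-oxide complex allows room temperature so that the acid- and base-sensitive γ-ketal enone is not opened to a benzotropone.

Step 7
Reactants: 8 achiral enone; 9 iodomethane
Product: 11 (3R,4S)-3,4-dimethyl C5 ketone with C1 dioxolane (methyl groups trans), via methylzinc enolate 10 (not isolated)
Conditions: Cu(OTf)2 (2 mol%), (R,S,S)-phosphoramidite from (R)-1,1'-bi-2-naphthol and bis[(S)-1-phenylethyl]amine (4 mol%), Zn(CH3)2 (1.5 equiv), toluene, −30 °C; then CH3I (10 equiv), HMPA, 0 °C to rt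
Reagents that add atoms: dimethylzinc C[Zn]C
Why: Cu(OTf)2 is reduced in the flask by Zn(CH3)2 to a monovalent copper–phosphoramidite complex that binds the cis enone of ring B as a π-complex, transfers methyl to C3 through a trivalent copper intermediate and leaves methylzinc enolate 10, which HMPA makes nucleophilic enough to be C-methylated at C4 by iodomethane. The closest known reaction type is the copper–phosphoramidite catalysed conjugate addition of dialkylzinc reagents to cyclohex-2-enone and cyclohept-2-enone with alkylation of the zinc enolate; no ring is closed. C3 is set by the ligand alone, since the symmetric dioxolane and the absence of any stereocentre leave no substrate bias, and the (R,S,S) enantiomer is expected by analogy with the simple cycloalkenones to give the (3R) centre. C4 is set by approach of iodomethane to the enolate face opposite the C3 methyl, and it is backed by the thermodynamic preference for the trans arrangement because C4 stays epimerisable next to the ketone. The step needs 1,4- over 1,2-addition (secured by the soft methylcopper species), facial selectivity (ligand) and a single C-alkylation (C4 is the only enolisable position because the other α-position is aryl carbon C5a).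

Step 8
Reactants: 11 (3R,4S)-dimethyl ketone
Product: 12 (3R,4S,5R)-C5 alcohol with C1 dioxolane (hydroxyl trans to the C4 methyl, cis to the C3 methyl)
Conditions: (S)-2-methyl-CBS-oxazaborolidine (0.5 equiv), BH3·SMe2 (1.0 equiv), THF, −20 °C; MeOH quench
Reagents that add atoms: none
Why: In the Corey–Bakshi–Shibata reduction the (S)-oxazaborolidine–borane complex binds the C5 ketone with ring A as the large and C4 as the small group and delivers hydride to the face that gives the (5R) carbinol, which is also the all-equatorial arrangement that a small hydride should favour on this ring.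

Step 9
Reactants: 12 (3R,4S,5R)-alcohol
Product: 13 tert-butyldimethylsilyl ether of 12
Conditions: t-BuMe2SiCl, imidazole, DMAP (cat.), DMF, 40 °C
Reagents that add atoms: tert-butyldimethylsilyl chloride CC(C)(C)[Si](C)(C)Cl
Why: Imidazole-promoted silylation protects the secondary benzylic alcohol without acid, so the dioxolane survives, and it masks a hydroxyl that would otherwise add across ring B to the C1 ketone as a bridged hemiketal once the ketal is removed.

Step 10
Reactants: 13 silyl ether with C1 dioxolane
Product: 14 C1 ketone, (3R,4S,5R)-5-silyloxy-3,4-dimethyl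
Conditions: PPTS, acetone–H2O (10:1), 50 °C
Reagents that add atoms: water O
Why: Acid-catalysed ketal hydrolysis is easy here because the ortho- and para-methoxy groups of ring A stabilise the C1 oxocarbenium ion, so pyridinium tosylate suffices and the secondary silyl ether and the C3, C4 and C5 centres are untouched.

Step 11
Reactants: 14 C1 ketone
Product: 15 C1 methoxymethylene enol ether (E/Z mixture)
Conditions: Ph3P(Cl)CH2OMe, KN(SiMe3)2, THF, 0 °C to rt
Reagents that add atoms: (methoxymethyl)triphenylphosphonium chloride COC[P+](c1ccccc1)(c1ccccc1)c1ccccc1.[Cl-]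
Why: Wittig methoxymethylenation with an excess of the reactive α-methoxy ylide adds the carbon that becomes C3' of ring C, and enolisation of the hindered ketone is harmless because no stereocentre is α to it.

Step 12
Reactants: 15 enol ether
Product: 16 C1 carbaldehyde (both C1 epimers)
Conditions: TsOH·H2O (cat.), acetone–H2O, rt
Reagents that add atoms: water O
Why: Acid-catalysed enol ether hydrolysis (protonation at C1, addition of water, loss of methanol) frees the aldehyde as a mixture of C1 epimers, which is of no consequence because C1 is next turned into an enolate and a quaternary centre.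

Step 13
Reactants: 16 C1 carbaldehyde; 17 1-methoxybut-3-en-2-one
Product: 20 spiro 2'-methoxycyclohex-2'-en-1'-one (ring C closed; C5', C6' are CH2; both C1 epimers), via Michael adduct 18 (not isolated), via aldol 19 (not isolated)
Conditions: KOH (cat.), MeOH–THF, 0 °C to 50 °C
Reagents that add atoms: none
Why: In this Robinson annulation the benzylic, fully substituted enolate of the aldehyde adds to the vinyl ketone to make C1 quaternary, and the methoxy-bearing α-carbon of the new ketone then closes six-membered ring C on the aldehyde by aldol condensation, the only ring size open to it, and dehydrates to the 2'-methoxy enone, the C1 epimers being carried on together because C1 loses its stereogenicity in step 16.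

Step 14
Reactants: 20 spiro 2'-methoxy enone
Product: 21 6'-hydroxy derivative of 20 (diastereomer mixture)
Conditions: KN(SiMe3)2, THF, −78 °C; then 2-(phenylsulfonyl)-3-phenyloxaziridine
Reagents that add atoms: 2-(phenylsulfonyl)-3-phenyloxaziridine O=S(=O)(c1ccccc1)N1OC1c1ccccc1
Why: α'-Hydroxylation of the potassium enolate by electrophilic oxygen transfer from the N-sulfonyloxaziridine occurs at C6', the only enolisable position of ring C, and the configuration of the new carbinol is irrelevant because it is oxidised in step 15.

Step 15
Reactants: 21 6'-hydroxy enone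
Product: 23 diosphenol (ring C as 6'-hydroxy-2'-methoxycyclohexa-2',5'-dien-1'-one), via diketone tautomer 22 (not isolated)
Conditions: Dess–Martin periodinane, NaHCO3, CH2Cl2, rt
Reagents that add atoms: none
Why: Dess–Martin oxidation of the α-hydroxy ketone gives the 1',6'-diketone, which should enolise towards C5' because the resulting cross-conjugated dienone is stabilised by conjugation and an internal hydrogen bond.

Step 16
Reactants: 23 diosphenol; 9 iodomethane
Product: 24 2',6'-dimethoxycyclohexa-2',5'-dien-1'-one (ring C symmetric, C1 no longer stereogenic), C5 silyl ether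
Conditions: K2CO3, acetone, 50 °C
Reagents that add atoms: none
Why: Williamson-type O-methylation of the acidic diosphenol via its potassium enolate makes ring C symmetric, so the C1 epimer mixture converges to one compound.

Step 17
Reactants: 24 dimethoxydienone silyl ether
Product: 25 (3R,4S,5R)-C5 alcohol with the spiro dimethoxydienone
Conditions: HF·pyridine, pyridine, THF, 0 °C to rt
Reagents that add atoms: none
Why: Fluoride-mediated desilylation with pyridine-buffered HF avoids basic fluoride, which could promote addition of the freed C5 alkoxide to the dienone, and does not touch the C5 configuration.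

Step 18
Reactants: 25 C5 alcohol
Product: 26 CNP0201356.1, the (3R,4S,5R)-C5 benzoate
Conditions: PhCOCl, pyridine, DMAP (cat.), CH2Cl2, 0 °C to rt
Reagents that add atoms: benzoyl chloride O=C(Cl)c1ccccc1
Why: DMAP-catalysed acylation through the N-benzoylpyridinium ion esterifies the C5 alcohol with retention and gives the target.

**Compound list**

1 | 3,4,5-trimethoxybenzaldehyde | COc1cc(C=O)cc(OC)c1OC | starting material
2 | (3-carboxypropyl)triphenylphosphonium bromide | OC(=O)CCC[P+](c1ccccc1)(c1ccccc1)c1ccccc1.[Br-] | starting material
3 | 5-(3,4,5-trimethoxyphenyl)pent-4-enoic acid (E/Z mixture) | COc1cc(C=CCCC(O)=O)cc(OC)c1OC | intermediate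
4 | 5-(3,4,5-trimethoxyphenyl)pentanoic acid | COc1cc(CCCCC(O)=O)cc(OC)c1OC | intermediate
5 | 2,3,4-trimethoxy-6,7,8,9-tetrahydro-5H-benzo[7]annulen-5-one (C1 ketone) | O=C1CCCCc2cc(OC)c(OC)c(OC)c12 | intermediate
6 | C1 spiro-1,3-dioxolane of 5 | O1CCOC12CCCCc1cc(OC)c(OC)c(OC)c12 | intermediate
7 | C5 ketone with C1 dioxolane | O1CCOC12CCCC(=O)c1cc(OC)c(OC)c(OC)c12 | intermediate
8 | achiral enone: C1 dioxolane, C3=C4, C5 ketone | O1CCOC12CC=CC(=O)c1cc(OC)c(OC)c(OC)c12 | intermediate
9 | iodomethane | CI | starting material
10 | methylzinc enolate (C4=C5–OZnCH3) of the (3R)-3-methyl ketone (not isolated) | O1CCOC12C[C@@H](C)C=C(O[Zn]C)c1cc(OC)c(OC)c(OC)c12 | intermediate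
11 | (3R,4S)-3,4-dimethyl C5 ketone with C1 dioxolane (trans) | O1CCOC12C[C@@H](C)[C@H](C)C(=O)c1cc(OC)c(OC)c(OC)c12 | intermediate
12 | (3R,4S,5R)-C5 alcohol with C1 dioxolane | O1CCOC12C[C@@H](C)[C@H](C)[C@@H](O)c1cc(OC)c(OC)c(OC)c12 | intermediate
13 | tert-butyldimethylsilyl ether of 12 | O1CCOC12C[C@@H](C)[C@H](C)[C@@H](O[Si](C)(C)C(C)(C)C)c1cc(OC)c(OC)c(OC)c12 | intermediate
14 | C1 ketone, (3R,4S,5R)-5-silyloxy-3,4-dimethyl | O=C1C[C@@H](C)[C@H](C)[C@@H](O[Si](C)(C)C(C)(C)C)c2cc(OC)c(OC)c(OC)c12 | intermediate
15 | C1 methoxymethylene enol ether (E/Z mixture) | COC=C1C[C@@H](C)[C@H](C)[C@@H](O[Si](C)(C)C(C)(C)C)c2cc(OC)c(OC)c(OC)c12 | intermediate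
16 | C1 carbaldehyde (both C1 epimers) | O=CC1C[C@@H](C)[C@H](C)[C@@H](O[Si](C)(C)C(C)(C)C)c2cc(OC)c(OC)c(OC)c12 | intermediate
17 | 1-methoxybut-3-en-2-one | COCC(=O)C=C | starting material
18 | Michael adduct: quaternary C1 bearing CHO and CH2CH2C(=O)CH2OCH3 (both C1 epimers, not isolated) | COCC(=O)CCC1(C=O)C[C@@H](C)[C@H](C)[C@@H](O[Si](C)(C)C(C)(C)C)c2cc(OC)c(OC)c(OC)c12 | intermediate
19 | aldol: ring C as 3'-hydroxy-2'-methoxycyclohexan-1'-one (diastereomer mixture, not isolated) | COC1C(O)C2(CCC1=O)C[C@@H](C)[C@H](C)[C@@H](O[Si](C)(C)C(C)(C)C)c1cc(OC)c(OC)c(OC)c12 | intermediate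
20 | spiro 2'-methoxycyclohex-2'-en-1'-one (both C1 epimers) | COC1=CC2(CCC1=O)C[C@@H](C)[C@H](C)[C@@H](O[Si](C)(C)C(C)(C)C)c1cc(OC)c(OC)c(OC)c12 | intermediate
21 | 6'-hydroxy-2'-methoxycyclohex-2'-en-1'-one (diastereomer mixture) | COC1=CC2(CC(O)C1=O)C[C@@H](C)[C@H](C)[C@@H](O[Si](C)(C)C(C)(C)C)c1cc(OC)c(OC)c(OC)c12 | intermediate
22 | 1',6'-diketone tautomer (not isolated) | COC1=CC2(CC(=O)C1=O)C[C@@H](C)[C@H](C)[C@@H](O[Si](C)(C)C(C)(C)C)c1cc(OC)c(OC)c(OC)c12 | intermediate
23 | diosphenol: 6'-hydroxy-2'-methoxycyclohexa-2',5'-dien-1'-one (both C1 epimers) | COC1=CC2(C=C(O)C1=O)C[C@@H](C)[C@H](C)[C@@H](O[Si](C)(C)C(C)(C)C)c1cc(OC)c(OC)c(OC)c12 | intermediate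
24 | spiro 2',6'-dimethoxycyclohexa-2',5'-dien-1'-one, (3R,4S,5R)-C5 silyl ether | COC1=CC2(C=C(OC)C1=O)C[C@@H](C)[C@H](C)[C@@H](O[Si](C)(C)C(C)(C)C)c1cc(OC)c(OC)c(OC)c12 | intermediate
25 | spiro 2',6'-dimethoxydienone, (3R,4S,5R)-C5 alcohol | COC1=CC2(C=C(OC)C1=O)C[C@@H](C)[C@H](C)[C@@H](O)c1cc(OC)c(OC)c(OC)c12 | intermediate
26 | CNP0201356.1, (3R,4S,5R)-C5 benzoate | COC1=CC2(C=C(OC)C1=O)C[C@@H](C)[C@H](C)[C@@H](OC(=O)c1ccccc1)c1cc(OC)c(OC)c(OC)c12 | target

**Step count and risks**

Total step count: 18. Longest linear sequence: 18 steps (1 to 26).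

Steps most likely to fail:

Step 7. The electron-rich aryl enone may take up methyl from zinc only slowly, the facial selectivity may be lower than with the simple cycloalkenones, and the weakly nucleophilic zinc enolate may be alkylated incompletely or more than once. The fallback sets out from enone 8. The methyl source would be changed to CH3MgBr with CuBr·SMe2 and a chiral ferrocenyl bisphosphine in t-BuOMe at −75 °C, and the magnesium enolate would be protonated to give the 3-methyl ketone F1. F1 has the same spatial arrangement at C3 as 11; its descriptor is S only because C2 then outranks C4. In a separate step F1 would be deprotonated with LiN(iPr)2 in THF at −78 °C and methylated with iodomethane 9 anti to the C3 methyl, with NaOMe/MeOH equilibration to the trans isomer if needed. The route is rejoined at 11.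

Step 13. The congested quaternary centre at C1 may fail to form because of retro-Michael reaction or polymerisation of the sensitive methoxy vinyl ketone, and the aldol closure through the methoxy-bearing carbon may stall. The fallback sets out from aldehyde 16. It would be annulated with the more robust but-3-en-2-one (KOH cat. or the pyrrolidine enamine) to give the spiro cyclohex-2'-en-1'-one F2. Nucleophilic epoxidation (H2O2, NaOH, MeOH, 0 °C) would give the 2',3'-epoxy ketone F3. Opening of F3 at C2' by methoxide with dehydration (KOH, MeOH, reflux) would introduce the 2'-methoxy enone. The route is rejoined at 20.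

Step 8. Hydride delivery may occur to the wrong face if the trans-dimethyl array and the catalyst are mismatched, giving the C5 epimer. The fallback sets out from ketone 11. Reduction with LiBH(s-Bu)3 in THF at −78 °C, with hydride anti to the C4 methyl, would give the (3R,4S,5S)-alcohol F4. Mitsunobu inversion (4-nitrobenzoic acid, PPh3, DIAD, toluene) would give the (3R,4S,5R)-4-nitrobenzoate F5. Methanolysis (K2CO3, MeOH) would rejoin the route at 12.

Further compounds
F1 | step 7 | 3-methyl C5 ketone with C1 dioxolane (C3 as in 11) | O1CCOC12C[C@@H](C)CC(=O)c1cc(OC)c(OC)c(OC)c12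
F2 | step 13 | spiro cyclohex-2'-en-1'-one without methoxy group on ring C, C5 silyl ether (both C1 epimers) | O=C1C=CC2(CC1)C[C@@H](C)[C@H](C)[C@@H](O[Si](C)(C)C(C)(C)C)c1cc(OC)c(OC)c(OC)c12
F3 | step 13 | 2',3'-epoxy ketone of F2 | O=C1CCC2(C3OC13)C[C@@H](C)[C@H](C)[C@@H](O[Si](C)(C)C(C)(C)C)c1cc(OC)c(OC)c(OC)c12
F4 | step 8 | (3R,4S,5S)-C5 alcohol with C1 dioxolane | O1CCOC12C[C@@H](C)[C@H](C)[C@H](O)c1cc(OC)c(OC)c(OC)c12
F5 | step 8 | (3R,4S,5R)-C5 4-nitrobenzoate with C1 dioxolane | O1CCOC12C[C@@H](C)[C@H](C)[C@@H](OC(=O)c3ccc(cc3)[N+](=O)[O-])c1cc(OC)c(OC)c(OC)c12
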